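**Retrosynthetic overview**
- The strategy rests on ring A: the ring oxygen O1 sits on C8a and the carbonyl carbon C4 on the neighbouring C4a, with the C5 oxygen flanking C4a. A C4a–C8a aryne can therefore take up the O–C(=O) unit of a carboxylic acid, and the C5 alkoxy group decides which end receives oxygen.
- Disconnection of O1–C8a, C4–C4a and O1–C2 in one operation leads to an o-silylaryl triflate (ring A) and a 3-arylpropiolic acid (ring B, C2, C3, C4 and both oxygens).
- The aryl–alkyne bond C1'–C2 is cut by Sonogashira coupling into propiolic acid and an aryl iodide made from 2,5-dimethoxybenzaldehyde.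
- The aryne precursor comes from 2,3-dihydroxy-4-methoxybenzaldehyde by benzylation, Dakin-type oxidation, ortho-bromination, O-to-C silyl shift and triflation.
- Ring order: both benzene rings are bought; the pyranone ring C is the only ring formed, in the key step, which also joins the halves. Hydrogenolysis of three benzyl ethers finishes the route; there is no stereochemistry to set.

Key step: step 10

Remark: the target is taken as the achiral flavone 5,6-dihydroxy-2-(4-hydroxy-2,5-dimethoxyphenyl)-7-methoxychromen-4-one. The three bought compounds are assumed commercial. In the key step the free acid is used, so that the HF/bifluoride formed with CsF supplies the C3 hydrogen.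

**Route**

Step 1
Reactants: 1 2,3-dihydroxy-4-methoxybenzaldehyde
Product: 2 2,3-bis(benzyloxy)-4-methoxybenzaldehyde
Conditions: BnBr (2.4 equiv), K2CO3, DMF, 60 °C
Reagents that add atoms: benzyl bromide, BrCc1ccccc1
Why: Williamson etherification, in which carbonate deprotonates both phenols (the chelated 2-OH needs the warm DMF) and each phenoxide displaces bromide from benzyl bromide while the aldehyde is inert.

Step 2
Reactants: 2 2,3-bis(benzyloxy)-4-methoxybenzaldehyde
Product: 4 2,3-bis(benzyloxy)-4-methoxyphenol, via 2,3-bis(benzyloxy)-4-methoxyphenyl formate 3 (not isolated)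
Conditions: mCPBA, CH2Cl2, 0 °C to rt; aq. NaHCO3 wash; then K2CO3 (cat.), MeOH, rt
Reagents that add atoms: meta-chloroperoxybenzoic acid (mCPBA), O=C(OO)c1cccc(Cl)c1
Why: Baeyer–Villiger (Dakin-type) oxidation, in which the electron-rich trialkoxyaryl group migrates in preference to hydride to give the aryl formate, which catalytic carbonate in methanol transesterifies to the phenol without touching the benzyl and methyl ethers.

Step 3
Reactants: 4 2,3-bis(benzyloxy)-4-methoxyphenol
Product: 5 6-bromo-2,3-bis(benzyloxy)-4-methoxyphenol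
Conditions: NBS (1.0 equiv), i-Pr2NH (cat.), CH2Cl2, 0 °C
Reagents that add atoms: N-bromosuccinimide, O=C1CCC(=O)N1Br
Why: Amine-mediated electrophilic aromatic bromination ortho to a free phenol; C6 is the only open ortho position and is activated by the OH and the para benzyloxy group, whereas the other free site C5 is served only by ether donors, so monobromination at C6 is expected.

Step 4
Reactants: 5 6-bromo-2,3-bis(benzyloxy)-4-methoxyphenol
Product: 6 [2,3-bis(benzyloxy)-6-bromo-4-methoxyphenoxy]trimethylsilane
Conditions: HMDS, THF, reflux; volatiles removed in vacuo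
Reagents that add atoms: hexamethyldisilazane, C[Si](C)(C)N[Si](C)(C)C
Why: O-silylation of the phenol with HMDS, driven by loss of ammonia, gives the aryl silyl ether needed for the silyl shift and leaves nothing that must be washed out before the organolithium step.

Step 5
Reactants: 6 [2,3-bis(benzyloxy)-6-bromo-4-methoxyphenoxy]trimethylsilane
Product: 9 2,3-bis(benzyloxy)-4-methoxy-6-(trimethylsilyl)phenyl trifluoromethanesulfonate, via ortho-lithiated aryl silyl ether 7 (not isolated), via lithium ortho-silylphenoxide 8 (not isolated)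
Conditions: n-BuLi, THF, −78 °C; then Tf2O, −78 °C to 0 °C
Reagents that add atoms: trifluoromethanesulfonic anhydride, O=S(=O)(OS(=O)(=O)C(F)(F)F)C(F)(F)F
Why: Bromine–lithium exchange followed by 1,3 O-to-C silyl migration (retro-Brook rearrangement) gives the ortho-silyl phenoxide, which Tf2O traps as the triflate; exchange at −78 °C should be much faster than benzylic deprotonation of the benzyl ethers.

Step 6
Reactants: 10 2,5-dimethoxybenzaldehyde
Product: 12 2,5-dimethoxyphenol, via 2,5-dimethoxyphenyl formate 11 (not isolated)
Conditions: mCPBA, CH2Cl2, rt; aq. NaHCO3 wash; then K2CO3 (cat.), MeOH, rt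
Reagents that add atoms: meta-chloroperoxybenzoic acid (mCPBA), O=C(OO)c1cccc(Cl)c1
Why: Baeyer–Villiger (Dakin-type) oxidation, in which the ortho-methoxy group promotes aryl migration to the aryl formate, and methanolysis then frees the phenol.

Step 7
Reactants: 12 2,5-dimethoxyphenol
Product: 13 2-(benzyloxy)-1,4-dimethoxybenzene
Conditions: BnBr, K2CO3, acetone, reflux
Reagents that add atoms: benzyl bromide, BrCc1ccccc1
Why: Williamson etherification of the single phenol with benzyl bromide under carbonate.

Step 8
Reactants: 13 2-(benzyloxy)-1,4-dimethoxybenzene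
Product: 14 1-(benzyloxy)-4-iodo-2,5-dimethoxybenzene
Conditions: NIS, TFA (cat.), MeCN, rt
Reagents that add atoms: N-iodosuccinimide, O=C1CCC(=O)N1I
Why: Electrophilic aromatic iodination with acid-activated NIS; the position para to the benzyloxy group and ortho to the 5-methoxy group is the most activated and least hindered site of this 1,2,4-trialkoxybenzene, as in substitution of 1,2,4-trimethoxybenzene at C5.

Step 9
Reactants: 14 1-(benzyloxy)-4-iodo-2,5-dimethoxybenzene; 15 propiolic acid
Product: 16 3-[4-(benzyloxy)-2,5-dimethoxyphenyl]prop-2-ynoic acid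
Conditions: Pd(PPh3)4 (5 mol%), DBU (2.4 equiv), DMSO, 35 °C; then aq. HCl
Reagents that add atoms: none
Why: Copper-free Sonogashira coupling of the aryl iodide with propiolic acid held as its DBU carboxylate forms the aryl–alkyne bond, and the mild temperature and absence of copper should keep the alkynoic acid from decarboxylating.

Step 10
Reactants: 9 2,3-bis(benzyloxy)-4-methoxy-6-(trimethylsilyl)phenyl trifluoromethanesulfonate; 16 3-[4-(benzyloxy)-2,5-dimethoxyphenyl]prop-2-ynoic acid
Product: 19 5,6-bis(benzyloxy)-2-[4-(benzyloxy)-2,5-dimethoxyphenyl]-7-methoxy-4H-chromen-4-one, via 3,4-bis(benzyloxy)-5-methoxybenzyne 17 (not isolated), via cesium o-acylphenoxide ynone 18 (not isolated)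
Conditions: 9 (1.5 equiv), CsF (4 equiv), THF, 125 °C, sealed tube
Reagents that add atoms: none
Why: Fluoride strips the silyl group of 9 and triflate departs to give aryne 17; the cesium carboxylate of 16 adds through oxygen to the aryne carbon remote from the benzyloxy group (future C8a, forming O1–C8a), the aryl anion left at future C4a attacks the neighbouring ester carbonyl in a 4-exo-trig closure (forming C4–C4a), and the benzoxetene alkoxide opens to the o-acylphenoxide 18, so that one acid oxygen becomes O1 and the other stays as the C4 carbonyl. The closest known reaction type is the fluoride-triggered intermolecular C–O insertion of arynes into carboxylic acids (O-arylation, then anionic acyl shift to o-hydroxyaryl ketones), which with arylpropiolic acids is known to run on to flavones. The pyranone ring then closes by 6-endo-dig oxa-Michael addition of the phenoxide of 18 to the ynone carbon bearing ring B (forming O1–C2), and the C3 carbanion is protonated by the HF/bifluoride generated from the acid. No stereocenter is created. The selectivity required is oxygen attack at C8a and not at C4a; it is secured by the benzyloxy group flanking the aryne bond, whose inductive pull and distortion of the triple bond make the remote carbon the electrophilic one and stabilise the anion developing next to it, while heating in THF favours the acyl shift over simple protonation of that anion.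

Step 11
Reactants: 19 5,6-bis(benzyloxy)-2-[4-(benzyloxy)-2,5-dimethoxyphenyl]-7-methoxy-4H-chromen-4-one
Product: 20 5,6-dihydroxy-2-(4-hydroxy-2,5-dimethoxyphenyl)-7-methoxy-4H-chromen-4-one (CNP0310413.0)
Conditions: H2 (1 atm), Pd/C (10 wt%), EtOAc–MeOH, rt
Reagents that add atoms: none
Why: Catalytic hydrogenolysis of the three benzyl aryl ethers over Pd/C under neutral conditions should leave the methyl ethers and the chromone enone (a vinylogous ester, not reduced at 1 atm and room temperature) intact.

**Compound list**
1 | 2,3-dihydroxy-4-methoxybenzaldehyde | COc1ccc(C=O)c(O)c1O | starting material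
2 | 2,3-bis(benzyloxy)-4-methoxybenzaldehyde | COc1ccc(C=O)c(OCc2ccccc2)c1OCc1ccccc1 | intermediate
3 | 2,3-bis(benzyloxy)-4-methoxyphenyl formate | COc1ccc(OC=O)c(OCc2ccccc2)c1OCc1ccccc1 | intermediate
4 | 2,3-bis(benzyloxy)-4-methoxyphenol | COc1ccc(O)c(OCc2ccccc2)c1OCc1ccccc1 | intermediate
5 | 6-bromo-2,3-bis(benzyloxy)-4-methoxyphenol | COc1cc(Br)c(O)c(OCc2ccccc2)c1OCc1ccccc1 | intermediate
6 | [2,3-bis(benzyloxy)-6-bromo-4-methoxyphenoxy]trimethylsilane | COc1cc(Br)c(O[Si](C)(C)C)c(OCc2ccccc2)c1OCc1ccccc1 | intermediate
7 | [3,4-bis(benzyloxy)-5-methoxy-2-(trimethylsilyloxy)phenyl]lithium | COc1cc([Li])c(O[Si](C)(C)C)c(OCc2ccccc2)c1OCc1ccccc1 | intermediate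
8 | lithium 2,3-bis(benzyloxy)-4-methoxy-6-(trimethylsilyl)phenoxide | COc1cc([Si](C)(C)C)c([O-])c(OCc2ccccc2)c1OCc1ccccc1.[Li+] | intermediate
9 | 2,3-bis(benzyloxy)-4-methoxy-6-(trimethylsilyl)phenyl trifluoromethanesulfonate | COc1cc([Si](C)(C)C)c(OS(=O)(=O)C(F)(F)F)c(OCc2ccccc2)c1OCc1ccccc1 | intermediate
10 | 2,5-dimethoxybenzaldehyde | COc1ccc(OC)c(C=O)c1 | starting material
11 | 2,5-dimethoxyphenyl formate | COc1ccc(OC)c(OC=O)c1 | intermediate
12 | 2,5-dimethoxyphenol | COc1ccc(OC)c(O)c1 | intermediate
13 | 2-(benzyloxy)-1,4-dimethoxybenzene | COc1ccc(OC)c(OCc2ccccc2)c1 | intermediate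
14 | 1-(benzyloxy)-4-iodo-2,5-dimethoxybenzene | COc1cc(OCc2ccccc2)c(OC)cc1I | intermediate
15 | propiolic acid | C#CC(=O)O | starting material
16 | 3-[4-(benzyloxy)-2,5-dimethoxyphenyl]prop-2-ynoic acid | COc1cc(OCc2ccccc2)c(OC)cc1C#CC(=O)O | intermediate
17 | 3,4-bis(benzyloxy)-5-methoxybenzyne | COC1=CC#CC(OCc2ccccc2)=C1OCc1ccccc1 | intermediate
18 | cesium 3,4-bis(benzyloxy)-2-{3-[4-(benzyloxy)-2,5-dimethoxyphenyl]prop-2-ynoyl}-5-methoxyphenoxide | COc1cc([O-])c(C(=O)C#Cc2cc(OC)c(OCc3ccccc3)cc2OC)c(OCc2ccccc2)c1OCc1ccccc1.[Cs+] | intermediate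
19 | 5,6-bis(benzyloxy)-2-[4-(benzyloxy)-2,5-dimethoxyphenyl]-7-methoxy-4H-chromen-4-one | COc1cc(-c2cc(=O)c3c(OCc4ccccc4)c(OCc4ccccc4)c(OC)cc3o2)c(OC)cc1OCc1ccccc1 | intermediate
20 | 5,6-dihydroxy-2-(4-hydroxy-2,5-dimethoxyphenyl)-7-methoxy-4H-chromen-4-one (CNP0310413.0) | COc1cc(-c2cc(=O)c3c(O)c(O)c(OC)cc3o2)c(OC)cc1O | target

**Count**
Total step count: 11. Longest linear sequence: 7 steps (steps 1, 2, 3, 4, 5, 10, 11 from compound 1).

**Steps most likely to fail**

Step 10. At 125 °C the cesium arylpropiolate may lose CO2 before it meets the aryne. The ynone phenoxide may also be diverted by 5-exo closure or by conjugate addition of fluoride or carboxylate, and the aryl anion may be protonated before the acyl shift. The fallback separates the acyl transfer from the pyranone construction; it sets out from triflate 9 and benzyl ether 13 and comes back at flavone 19. Treating 9 with acetic acid and CsF in THF at 125 °C, the same C–O insertion with a simple acid that can neither decarboxylate nor act as a Michael acceptor, should give 1-[2,3-bis(benzyloxy)-6-hydroxy-4-methoxyphenyl]ethan-1-one F1. Vilsmeier–Haack formylation of 13 (POCl3, DMF) should give 4-(benzyloxy)-2,5-dimethoxybenzaldehyde F2, formylated para to the benzyloxy group like the iodination. Claisen–Schmidt condensation of F1 with F2 (KOH, EtOH, rt) should give (E)-1-[2,3-bis(benzyloxy)-6-hydroxy-4-methoxyphenyl]-3-[4-(benzyloxy)-2,5-dimethoxyphenyl]prop-2-en-1-one F3. Oxidative cyclisation of this 2'-hydroxychalcone with catalytic I2 in DMSO at 120 °C should deliver 19.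

Step 9. Palladium-mediated decarboxylation of the alkynoic acid, followed by a second coupling to the diarylalkyne, may compete, and oxidative addition to the electron-rich ortho-substituted iodide may be slow. The fallback installs the alkyne first and the carboxyl group last; it sets out from iodide 14 and comes back at acid 16. Sonogashira coupling of 14 with trimethylsilylacetylene (Pd(PPh3)2Cl2, CuI, Et3N, THF, 50 °C) should give {[4-(benzyloxy)-2,5-dimethoxyphenyl]ethynyl}trimethylsilane F4. Desilylation (K2CO3, MeOH) should give 1-(benzyloxy)-4-ethynyl-2,5-dimethoxybenzene F5. Deprotonation with n-BuLi in THF at −78 °C, quench with CO2 and acidification should give 16.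

Step 3. Bromination may occur in part at C5 (ortho to the methoxy group), or go on to the dibromide, which would carry the wrong substitution into the aryne precursor. The fallback places the silyl group by directed ortho-metalation, where the only free position ortho to the directing group is C6; it sets out from phenol 4 and comes back at triflate 9, bypassing steps 3 to 5. Carbamoylation of 4 (NaH, ClC(O)NEt2, THF) should give 2,3-bis(benzyloxy)-4-methoxyphenyl N,N-diethylcarbamate F6. Ortho-lithiation with s-BuLi/TMEDA in THF at −78 °C and quench with TMSCl should give 2,3-bis(benzyloxy)-4-methoxy-6-(trimethylsilyl)phenyl N,N-diethylcarbamate F7. Reductive removal of the carbamate with LiAlH4 in THF should give 2,3-bis(benzyloxy)-4-methoxy-6-(trimethylsilyl)phenol F8. Triflation (Tf2O, pyridine, CH2Cl2, 0 °C) should give 9.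

**Further compounds**
F1 | step 10 | 1-[2,3-bis(benzyloxy)-6-hydroxy-4-methoxyphenyl]ethan-1-one | COc1cc(O)c(C(C)=O)c(OCc2ccccc2)c1OCc1ccccc1
F2 | step 10 | 4-(benzyloxy)-2,5-dimethoxybenzaldehyde | COc1cc(OCc2ccccc2)c(OC)cc1C=O
F3 | step 10 | (E)-1-[2,3-bis(benzyloxy)-6-hydroxy-4-methoxyphenyl]-3-[4-(benzyloxy)-2,5-dimethoxyphenyl]prop-2-en-1-one | COc1cc(O)c(C(=O)/C=C/c2cc(OC)c(OCc3ccccc3)cc2OC)c(OCc2ccccc2)c1OCc1ccccc1
F4 | step 9 | {[4-(benzyloxy)-2,5-dimethoxyphenyl]ethynyl}trimethylsilane | COc1cc(OCc2ccccc2)c(OC)cc1C#C[Si](C)(C)C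
F5 | step 9 | 1-(benzyloxy)-4-ethynyl-2,5-dimethoxybenzene | COc1cc(OCc2ccccc2)c(OC)cc1C#C
F6 | step 3 | 2,3-bis(benzyloxy)-4-methoxyphenyl N,N-diethylcarbamate | COc1ccc(OC(=O)N(CC)CC)c(OCc2ccccc2)c1OCc1ccccc1
F7 | step 3 | 2,3-bis(benzyloxy)-4-methoxy-6-(trimethylsilyl)phenyl N,N-diethylcarbamate | COc1cc([Si](C)(C)C)c(OC(=O)N(CC)CC)c(OCc2ccccc2)c1OCc1ccccc1
F8 | step 3 | 2,3-bis(benzyloxy)-4-methoxy-6-(trimethylsilyl)phenol | COc1cc([Si](C)(C)C)c(O)c(OCc2ccccc2)c1OCc1ccccc1
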